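A direct plan would O-propargylate the phenol A1, methyl dihydroferulate, and convert the alkyne, by hydroboration and an iridium-hydride double-bond shift, into the (E)-γ-aryloxyallylboronate A2.
A2 would be added to the aldehyde A3, 3,4-diacetoxybenzaldehyde, under a chiral phosphoric acid to give homoallylic alcohol A4; ozonolysis to aldehyde A5 and LiBH4 reduction in the same flask would finish the route.
Its weakest steps would be:
- The isomerisation/allylboration relay, which sets both stereocentres: an aryloxy-substituted allylboronate of this kind is untested, any loss of E geometry or 1,3-boron shift would appear directly as the threo isomer, and the face selection by the acid on such a boronate is unproven.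
- The ozonolysis: ozone would meet two electron-rich arenes, and the α-aryloxy-β-hydroxy aldehyde A5 could epimerise at C8 or undergo retro-aldol cleavage before hydride reaches it.
- The vinyl group as a stand-in for CH2OH: hydroboration, isomerisation and ozonolysis all handle a carbon that is installed only to be cut off again.

Retrosynthetic overview
- The target's core is the C7(OH)–C8(OAr)–C9H2OH unit between the catechol ring (ring A) and the guaiacyl ether ring (ring B). C7–O and C8–H would be added together, syn, across the C7=C8 bond of the (Z)-2-aryloxycinnamyl alcohol 8, with the C9 hydroxyl carrying the silicon that is delivered to C7.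
- The Z-alkene (ring A cis to the aryloxy group) would come from aldol condensation of aryloxyacetate 3 with aldehyde 4. Rings A and B are bought; the only ring closed is a transient 1,2-oxasilolane (5-endo), opened again by oxidation.
- The erythro relationship is encoded in the thermodynamically favoured alkene geometry, not in a boronate relay. There is no ozonolysis, no α-aryloxy aldehyde and no sacrificial carbon.

Key step: step 4

Assumption: the facial sense of the rhodium–BINAP catalyst on this 2-aryloxy substrate cannot be predicted with certainty from the parent cinnamyl case; the enantiomer of BINAP would be chosen so that silicon is delivered to the Si face of C7.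

Step 1
Reactants: 1 methyl 3-(4-hydroxy-3-methoxyphenyl)propanoate (methyl dihydroferulate); 2 methyl bromoacetate
Product: 3 methyl 2-[2-methoxy-4-(3-methoxy-3-oxopropyl)phenoxy]acetate
Conditions: 2 (1.2 equiv), K2CO3 (1.5 equiv), acetone, reflux, 6 h
Reagents that add atoms: methyl bromoacetate COC(=O)CBr
Why: Williamson ether synthesis, in which the phenoxide displaces the activated primary bromide by SN2; both methyl esters are inert and no stereocentre is involved.

Step 2
Reactants: 3 methyl 2-[2-methoxy-4-(3-methoxy-3-oxopropyl)phenoxy]acetate; 4 3,4-bis(benzyloxy)benzaldehyde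
Product: 7 methyl (2Z)-3-[3,4-bis(benzyloxy)phenyl]-2-[2-methoxy-4-(3-methoxy-3-oxopropyl)phenoxy]prop-2-enoate, via aldol adduct 5 (not isolated), via β-mesylate 6 (not isolated)
Conditions: LiN(SiMe3)2 (1.05 equiv), THF, −78 °C; 4 (1.0 equiv), −78 °C; MsCl (1.3 equiv), −78 → 0 °C; DBU (3 equiv), 0 °C → rt; recrystallisation
Reagents that add atoms: none
Why: Aldol addition of the α-aryloxy ester enolate (this α-CH2 is clearly more acidic than the propanoate α-CH2), then E1cB elimination of the mesylate, in which both aldol diastereomers pass through the same ester enolate and should converge on the more stable Z-alkene (ring A trans to CO2Me, cis to the aryloxy group); no stereocentre remains.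

Step 3
Reactants: 7 methyl (2Z)-3-[3,4-bis(benzyloxy)phenyl]-2-[2-methoxy-4-(3-methoxy-3-oxopropyl)phenoxy]prop-2-enoate
Product: 8 (2Z)-3-[3,4-bis(benzyloxy)phenyl]-2-[4-(3-hydroxypropyl)-2-methoxyphenoxy]prop-2-en-1-ol
Conditions: i-Bu2AlH (5.5 equiv), CH2Cl2, −78 → 0 °C; aq potassium sodium tartrate
Reagents that add atoms: none
Why: Aluminium hydride 1,2-reduction of the enoate to the allylic alcohol and of the saturated ester to the primary alcohol in one operation; benzyl ethers, aryl ethers and the alkene geometry are not touched.

Step 4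
Reactants: 8 (2Z)-3-[3,4-bis(benzyloxy)phenyl]-2-[4-(3-hydroxypropyl)-2-methoxyphenoxy]prop-2-en-1-ol; 9 1,1,3,3-tetramethyldisilazane
Product: 12 (1S,2R)-1-[3,4-bis(benzyloxy)phenyl]-2-[4-(3-hydroxypropyl)-2-methoxyphenoxy]propane-1,3-diol, via bis(dimethylsilyl) ether 10 (not isolated), via trans-oxasilolane 11 (not isolated)
Conditions: (a) 9 (5 equiv, neat), 60 °C, 2 h, then vacuum; (b) [Rh(nbd)(BINAP)]BF4 (2 mol %, enantiomer matched to the required C7 configuration; nbd removed with H2, then Ar), CH2Cl2, 25–40 °C; (c) KF (4 equiv), KHCO3 (4 equiv), 30% H2O2 (12 equiv), THF/MeOH 1:1, 0 °C → rt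
Reagents that add atoms: hydrogen peroxide OO
Why: Proposed new method: enantioselective 5-endo intramolecular hydrosilylation of a 2-aryloxy-substituted, trisubstituted allylic silyl ether, in which the cationic rhodium–BINAP centre would add the allylic Si–H bond oxidatively, the C7=C8 bond would insert into Rh–Si (silicon to C7, rhodium to C8, so that no rhodium alkyl with a β-aryloxy group arises) and C–H reductive elimination would place hydrogen on C8 on the same face and release oxasilolane 11; the closest known reaction types are the rhodium–diphosphine-catalysed enantioselective intramolecular hydrosilylation of cinnamyl silyl ethers to 1-arylpropane-1,3-diols and the platinum-catalysed intramolecular hydrosilylation of 2-alkoxyallyl silyl ethers, in which hydrogen likewise goes to the oxygen-bearing carbon. The one ring closed, the 1,2-oxasilolane, forms in the 5-endo mode because the C9–O–Si tether could reach C8 only through a four-membered ring. C7 is set by the catalyst, which must deliver silicon to the Si face of C7; C8 then follows without a second choice, because syn addition to the Z-alkene can only give the erythro pair, here 7S,8R. The Tamao oxidation then replaces C7–Si by C7–OH with retention and frees the C9 and propyl hydroxyls (the remote O–SiMe2H group is a bystander and is hydrolysed). The step needs face selectivity, no E/Z isomerisation before insertion and no loss of the β-aryloxy group: the tether fixes the regiochemistry, the polarity of the enol ether (hydrogen to the oxygen-bearing C8) matches it, and in the five-membered ring the C7–Si and C8–OAr bonds are held near gauche, which disfavours anti-elimination until the C–Si bond is oxidised.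

Step 5
Reactants: 12 (1S,2R)-1-[3,4-bis(benzyloxy)phenyl]-2-[4-(3-hydroxypropyl)-2-methoxyphenoxy]propane-1,3-diol
Product: 13 (1S,2R)-1-(3,4-dihydroxyphenyl)-2-[4-(3-hydroxypropyl)-2-methoxyphenoxy]propane-1,3-diol (target)
Conditions: H2 (1 atm), 10% Pd/C, EtOAc/EtOH 1:1, rt; stopped at 2 equiv H2
Reagents that add atoms: none
Why: Hydrogenolysis of the two aryl benzyl ethers under neutral conditions, where the acid-sensitive benzylic C7–OH should survive and the alkyl aryl ether at C8 is not benzylic; neither stereocentre is touched.

Compound list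
1 | methyl 3-(4-hydroxy-3-methoxyphenyl)propanoate | COC(=O)CCc1ccc(O)c(OC)c1 | starting material
2 | methyl bromoacetate | COC(=O)CBr | starting material
3 | methyl 2-[2-methoxy-4-(3-methoxy-3-oxopropyl)phenoxy]acetate | COC(=O)CCc1ccc(OCC(=O)OC)c(OC)c1 | intermediate
4 | 3,4-bis(benzyloxy)benzaldehyde | O=Cc1ccc(OCc2ccccc2)c(OCc2ccccc2)c1 | starting material
5 | methyl 3-[3,4-bis(benzyloxy)phenyl]-3-hydroxy-2-[2-methoxy-4-(3-methoxy-3-oxopropyl)phenoxy]propanoate (racemic mixture of diastereomers) | COC(=O)CCc1ccc(OC(C(=O)OC)C(O)c2ccc(OCc3ccccc3)c(OCc3ccccc3)c2)c(OC)c1 | intermediate (not isolated)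
6 | methyl 3-[3,4-bis(benzyloxy)phenyl]-3-(methanesulfonyloxy)-2-[2-methoxy-4-(3-methoxy-3-oxopropyl)phenoxy]propanoate (mixture of diastereomers) | COC(=O)CCc1ccc(OC(C(=O)OC)C(OS(C)(=O)=O)c2ccc(OCc3ccccc3)c(OCc3ccccc3)c2)c(OC)c1 | intermediate (not isolated)
7 | methyl (2Z)-3-[3,4-bis(benzyloxy)phenyl]-2-[2-methoxy-4-(3-methoxy-3-oxopropyl)phenoxy]prop-2-enoate | COC(=O)CCc1ccc(O/C(C(=O)OC)=C\c2ccc(OCc3ccccc3)c(OCc3ccccc3)c2)c(OC)c1 | intermediate
8 | (2Z)-3-[3,4-bis(benzyloxy)phenyl]-2-[4-(3-hydroxypropyl)-2-methoxyphenoxy]prop-2-en-1-ol | OCCCc1ccc(O/C(CO)=C\c2ccc(OCc3ccccc3)c(OCc3ccccc3)c2)c(OC)c1 | intermediate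
9 | 1,1,3,3-tetramethyldisilazane | C[SiH](C)N[SiH](C)C | starting material
10 | bis(dimethylsilyl) ether of 8 (Z) | C[SiH](C)OCCCc1ccc(O/C(CO[SiH](C)C)=C\c2ccc(OCc3ccccc3)c(OCc3ccccc3)c2)c(OC)c1 | intermediate (not isolated)
11 | (3S,4R)-3-[3,4-bis(benzyloxy)phenyl]-4-{4-[3-(dimethylsilyloxy)propyl]-2-methoxyphenoxy}-2,2-dimethyl-1,2-oxasilolane (aryl and aryloxy trans) | COc1cc(CCCO[SiH](C)C)ccc1O[C@@H]1CO[Si](C)(C)[C@H]1c1ccc(OCc2ccccc2)c(OCc2ccccc2)c1 | intermediate (not isolated)
12 | (1S,2R)-1-[3,4-bis(benzyloxy)phenyl]-2-[4-(3-hydroxypropyl)-2-methoxyphenoxy]propane-1,3-diol | COc1cc(CCCO)ccc1O[C@H](CO)[C@@H](O)c1ccc(OCc2ccccc2)c(OCc2ccccc2)c1 | intermediate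
13 | (1S,2R)-1-(3,4-dihydroxyphenyl)-2-[4-(3-hydroxypropyl)-2-methoxyphenoxy]propane-1,3-diol | COc1cc(CCCO)ccc1O[C@H](CO)[C@@H](O)c1ccc(O)c(O)c1 | target

Total step count: 5. Longest linear sequence: 5 steps (1 → 3 → 7 → 8 → 12 → 13).

Steps most likely to fail

Step 4 (proposed new method). The catalyst might discriminate the two faces of the trisubstituted enol ether poorly, the 5-endo insertion might be slow, a rhodium hydride might isomerise the alkene before insertion (a leak into the threo series), or the β-aryloxy group might be lost from a C7-metalated species. The fallback uses known chemistry and sets out from 8. Both hydroxyls would be silylated (TBSCl, imidazole, DMF) to the bis(tert-butyldimethylsilyl) ether of 8, F1. Reagent-controlled syn-hydroboration with monoisopinocampheylborane (antipode chosen for Si-face attack at C7, Et2O, −25 °C; boron to the less substituted C7, β to the enol oxygen), then oxidation with NaBO3·4H2O, would give the 9,9'-bis-silyl ether of 12, F2; it would be erythro by the same syn-addition logic. TBAF in THF would come back to the route at 12.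

Step 2. The enolate might form in part at the propanoate ester, the aldolate might revert on mesylation, or the elimination might give an E/Z mixture that is hard to separate. The fallback sets out from 1. Rhodium-carbenoid O–H insertion with trimethyl diazophosphonoacetate (Rh2(OAc)4, toluene, 80 °C) would give methyl 2-(dimethoxyphosphoryl)-2-[2-methoxy-4-(3-methoxy-3-oxopropyl)phenoxy]acetate, F3. A Horner–Wadsworth–Emmons reaction with 4 (LiCl, DBU, MeCN) would come back to the route at 7; any E isomer would be equilibrated to Z with a trace of iodine in light or removed by crystallisation.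

Step 5. Hydrogenolysis might also cleave the benzylic C7–O bond next to the electron-rich ring A, or continue after the benzyl groups are gone. The fallback sets out from 12 and makes no new compound, which is the entry F0. The three hydroxyls would be deprotonated (n-BuLi, THF, −78 °C) and the two aryl benzyl ethers cleaved by electron transfer from lithium 4,4'-di-tert-butylbiphenylide (THF, −78 °C, then NH4Cl). The C7–O bond then sits on an alkoxide and should not be reduced; the sequence arrives at 13.

Further compounds
F1 | step 4 | (2Z)-bis(tert-butyldimethylsilyl) ether of 8 | CC(C)(C)[Si](C)(C)OCCCc1ccc(O/C(CO[Si](C)(C)C(C)(C)C)=C\c2ccc(OCc3ccccc3)c(OCc3ccccc3)c2)c(OC)c1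
F2 | step 4 | (1S,2R)-1-[3,4-bis(benzyloxy)phenyl]-3-(tert-butyldimethylsilyloxy)-2-{4-[3-(tert-butyldimethylsilyloxy)propyl]-2-methoxyphenoxy}propan-1-ol | COc1cc(CCCO[Si](C)(C)C(C)(C)C)ccc1O[C@H](CO[Si](C)(C)C(C)(C)C)[C@@H](O)c1ccc(OCc2ccccc2)c(OCc2ccccc2)c1
F3 | step 2 | methyl 2-(dimethoxyphosphoryl)-2-[2-methoxy-4-(3-methoxy-3-oxopropyl)phenoxy]acetate | COC(=O)CCc1ccc(OC(C(=O)OC)P(=O)(OC)OC)c(OC)c1
F0 | step 5 | none | none
A1 | direct plan | methyl 3-(4-hydroxy-3-methoxyphenyl)propanoate (methyl dihydroferulate) | COC(=O)CCc1ccc(O)c(OC)c1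
A2 | direct plan | methyl 3-(3-methoxy-4-{[(1E)-3-(4,4,5,5-tetramethyl-1,3,2-dioxaborolan-2-yl)prop-1-en-1-yl]oxy}phenyl)propanoate | COC(=O)CCc1ccc(O/C=C/CB2OC(C)(C)C(C)(C)O2)c(OC)c1
A3 | direct plan | 3,4-diacetoxybenzaldehyde | CC(=O)Oc1ccc(C=O)cc1OC(C)=O
A4 | direct plan | 4-[(1S,2R)-1-hydroxy-2-{2-methoxy-4-(3-methoxy-3-oxopropyl)phenoxy}but-3-en-1-yl]benzene-1,2-diyl diacetate | COC(=O)CCc1ccc(O[C@H](C=C)[C@@H](O)c2ccc(OC(C)=O)c(OC(C)=O)c2)c(OC)c1
A5 | direct plan | (2S,3S)-3-(3,4-diacetoxyphenyl)-3-hydroxy-2-[2-methoxy-4-(3-methoxy-3-oxopropyl)phenoxy]propanal | COC(=O)CCc1ccc(O[C@H](C=O)[C@@H](O)c2ccc(OC(C)=O)c(OC(C)=O)c2)c(OC)c1
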